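## Retrosynthetic overview

1. The 2-formyloxirane is made last from an isopropenyl group (allylic oxidation, Sharpless epoxidation, oxidation of the primary alcohol); the C6 carbinol is re-set beforehand by oxidation and axial hydride delivery.
2. Key disconnection: the two cyclohexane bonds that flank the lactone ring fusion, C3–C4 and C5–C6. This is a formal [4+2] annulation of a 1,4-dielectrophile (C6 aldehyde plus C3 acylal) with positions 4 and 5 of a 2-silyloxy-3-(silylmethyl)furan.
3. Enabling feature: the lactone carbons C4 and C5 sit between two oxygen-bearing ring carbons in a 1,4-relationship (C3 O-isobutyrate, C6 OH), and C4 carries the exo-methylene carbon. This is the retron of a vinylogous aldol at the butenolide γ-carbon followed by a 2-(silylmethyl)acrylate-type allylation at the β-carbon; the C3 isobutyrate is what remains of the acylal.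
4. The dielectrophile gets its vicinal quaternary/tertiary centres (C1, C2) from an enantioselective boron-enolate Ireland–Claisen rearrangement of an (E)-allyl 3-methylbut-3-enoate made from isoprene monoxide.
5. Ring order: the lactone ring is brought in as the aromatic furan and dearomatised; the cyclohexane ring closes in the key step; the epoxide is formed last.

Key step: step 11

Remark on locants: ring carbons are called C1 (quaternary, CH3 and vinyl), C2 (CH with the three-carbon side chain), C3 (CH–O-isobutyrate), C4 and C5 (lactone ring fusion; C4 bears the methylene-bearing α-carbon, C5 the lactone oxygen) and C6 (CH–OH).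

Assumption: the (R,R)-enantiomer of the diazaborolidine controller in step 3 is taken to deliver the (2S,3S)-acid 5; if the sense of induction is the opposite, the (S,S)-controller is used instead.

## Route

Step 1
Reactants: 1 2-methyl-2-vinyloxirane (isoprene monoxide, racemic); 2 3-methylbut-3-enoic acid
Product: 3 (E)-4-hydroxy-3-methylbut-2-en-1-yl 3-methylbut-3-enoate
Conditions: Pd(PPh3)4 (1 mol%), THF, 0 °C to rt
Reagents that add atoms: none
Why: Tsuji–Trost-type opening of a vinyl epoxide by a carboxylic acid: zerovalent palladium ionises the allylic C–O bond and the carboxylate attacks the unhindered CH2 terminus of the syn π-allyl complex, which should give the 1,4-adduct with the (E)-trisubstituted alkene; no stereocentre is formed.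

Step 2
Reactants: 3 (E)-4-hydroxy-3-methylbut-2-en-1-yl 3-methylbut-3-enoate
Product: 4 (E)-4-[(tert-butyldiphenylsilyl)oxy]-3-methylbut-2-en-1-yl 3-methylbut-3-enoate
Conditions: TBDPSCl, imidazole, DMF, 0 °C to rt
Reagents that add atoms: tert-butyldiphenylsilyl chloride CC(C)(C)[Si](Cl)(c1ccccc1)c1ccccc1
Why: Standard silylation of a primary allylic alcohol with a group that survives the boron Lewis acid of step 3 and the acylal formation of step 6.

Step 3
Reactants: 4 (E)-4-[(tert-butyldiphenylsilyl)oxy]-3-methylbut-2-en-1-yl 3-methylbut-3-enoate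
Product: 5 (2S,3S)-3-{[(tert-butyldiphenylsilyl)oxy]methyl}-3-methyl-2-(prop-1-en-2-yl)pent-4-enoic acid
Conditions: (4R,5R)-2-bromo-4,5-diphenyl-1,3-bis(p-tolylsulfonyl)-1,3,2-diazaborolidine [from the (R,R)-bis-sulfonamide and BBr3, CH2Cl2], Et3N, toluene/hexane, −78 °C, then 4 °C; aqueous work-up
Reagents that add atoms: none
Why: Enantioselective Ireland–Claisen rearrangement of a chiral boron enolate: the (E)-allyl terminus and the enolate with the isopropenyl group cis to the allylic oxygen pass through a chair transition state (methyl axial, silyloxymethyl equatorial), which sets the C1/C2 relative configuration and the new vinyl group, while the C2-symmetric sulfonamide ligand on boron selects the enolate face and so the absolute configuration.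

Step 4
Reactants: 5 (2S,3S)-3-{[(tert-butyldiphenylsilyl)oxy]methyl}-3-methyl-2-(prop-1-en-2-yl)pent-4-enoic acid
Product: 6 (2S,3S)-3-{[(tert-butyldiphenylsilyl)oxy]methyl}-3-methyl-2-(prop-1-en-2-yl)pent-4-en-1-ol
Conditions: LiAlH4, Et2O, 0 °C
Reagents that add atoms: none
Why: Hydride reduction of the carboxylic acid to the primary alcohol, which leaves both stereocentres, the alkenes and the silyl ether untouched.

Step 5
Reactants: 6 (2S,3S)-3-{[(tert-butyldiphenylsilyl)oxy]methyl}-3-methyl-2-(prop-1-en-2-yl)pent-4-en-1-ol
Product: 7 (2S,3S)-3-{[(tert-butyldiphenylsilyl)oxy]methyl}-3-methyl-2-(prop-1-en-2-yl)pent-4-enal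
Conditions: Dess–Martin periodinane, NaHCO3, CH2Cl2, 0 °C; used at once
Reagents that add atoms: none
Why: Dess–Martin oxidation under buffered, non-enolising conditions, so that the α-stereocentre (C2) of this β,γ-unsaturated aldehyde should neither epimerise nor move into conjugation.

Step 6
Reactants: 7 (2S,3S)-3-{[(tert-butyldiphenylsilyl)oxy]methyl}-3-methyl-2-(prop-1-en-2-yl)pent-4-enal
Product: 8 (2S,3S)-3-{[(tert-butyldiphenylsilyl)oxy]methyl}-3-methyl-2-(prop-1-en-2-yl)pent-4-ene-1,1-diyl bis(2-methylpropanoate)
Conditions: isobutyric anhydride, Sc(OTf)3 (2 mol%), MeCN, 0 °C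
Reagents that add atoms: isobutyric anhydride CC(C)C(=O)OC(=O)C(C)C
Why: Lewis acid-catalysed acylal (geminal diester) formation from an aldehyde and an anhydride, which stores C3 at the aldehyde level in a form that is inert to a silyl dienolate at low temperature and already carries the isobutyrate of the target.

Step 7
Reactants: 8 (2S,3S)-3-{[(tert-butyldiphenylsilyl)oxy]methyl}-3-methyl-2-(prop-1-en-2-yl)pent-4-ene-1,1-diyl bis(2-methylpropanoate)
Product: 9 (2S,3S)-3-(hydroxymethyl)-3-methyl-2-(prop-1-en-2-yl)pent-4-ene-1,1-diyl bis(2-methylpropanoate)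
Conditions: HF·pyridine, THF, 0 °C to rt
Reagents that add atoms: none
Why: Fluoride cleavage of the silyl ether under acidic, non-nucleophilic conditions, which an acylal (labile to base, stable to mild acid) should tolerate.

Step 8
Reactants: 9 (2S,3S)-3-(hydroxymethyl)-3-methyl-2-(prop-1-en-2-yl)pent-4-ene-1,1-diyl bis(2-methylpropanoate)
Product: 10 (2S,3S)-3-formyl-3-methyl-2-(prop-1-en-2-yl)pent-4-ene-1,1-diyl bis(2-methylpropanoate)
Conditions: Dess–Martin periodinane, NaHCO3, CH2Cl2, 0 °C to rt
Reagents that add atoms: none
Why: Dess–Martin oxidation of the neopentyl alcohol to the non-enolisable α-quaternary aldehyde, conditions to which the acylal is inert.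

Step 9
Reactants: 11 3-bromofuran-2(5H)-one
Product: 12 3-[(trimethylsilyl)methyl]furan-2(5H)-one
Conditions: Me3SiCH2MgCl, ZnCl2, THF, 0 °C; then 11, PdCl2(dppf) (3 mol%), THF, rt to 50 °C
Reagents that add atoms: (trimethylsilyl)methylmagnesium chloride C[Si](C)(C)C[Mg]Cl
Why: Negishi cross-coupling of an α-bromo butenolide with a (silylmethyl)zinc reagent, the standard way from a vinyl halide to an allylsilane; the zinc reagent does not attack the lactone.

Step 10
Reactants: 12 3-[(trimethylsilyl)methyl]furan-2(5H)-one
Product: 13 tert-butyldimethyl({3-[(trimethylsilyl)methyl]furan-2-yl}oxy)silane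
Conditions: TBSOTf, Et3N, CH2Cl2, 0 °C
Reagents that add atoms: tert-butyldimethylsilyl triflate CC(C)(C)[Si](C)(C)OS(=O)(=O)C(F)(F)F
Why: Soft enolisation (silyl triflate and amine) at the butenolide γ-position gives the aromatic 2-silyloxyfuran, in which the C–Si bond is a furylmethylsilane and therefore dormant.

Step 11
Reactants: 10 (2S,3S)-3-formyl-3-methyl-2-(prop-1-en-2-yl)pent-4-ene-1,1-diyl bis(2-methylpropanoate); 13 tert-butyldimethyl({3-[(trimethylsilyl)methyl]furan-2-yl}oxy)silane
Product: 15 cis-fused α-methylene-γ-butyrolactone/cyclohexane with C1 methyl and vinyl and C2 isopropenyl and C3 equatorial O-isobutyrate and axial C6 hydroxyl (C6 epimer of 17), via vinylogous aldol adduct 14 (not isolated)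
Conditions: 13 (1.1 equiv), BF3·OEt2 (2.5 equiv), CH2Cl2, −78 °C, 2 h; then −78 to 0 °C; sat. aq. NaHCO3
Reagents that add atoms: none
Why: Proposed new method: at −78 °C BF3 activates only the free C6 aldehyde, which is attacked by C5 of the 2-silyloxyfuran (vinylogous Mukaiyama aldol, the closest known reaction being the BF3-mediated addition of 2-silyloxyfurans to aldehydes), and this dearomatisation turns the dormant furylmethylsilane into a 2-(silylmethyl)butenolide, an allylsilane nucleophilic at C4; on warming, BF3 ionises the C3 acylal to an acyloxycarbenium ion that C4 traps intramolecularly with loss of Me3Si (Hosomi–Sakurai allylation of acylals and the 2-(silylmethyl)acrylate route to α-methylene lactones are the known parts, their coupling in one flask with a furan as a 4,5-bis-nucleophile is new). The lactone ring comes from the furan; the cyclohexane ring closes by a chair-like 6-exo-trig attack of C4 on the exocyclic C3=O+ bond, and the exo-methylene group and the C3 isobutyrate appear in the same event. C4 is fixed by the tether on C5, which allows attack only on the same face of the butenolide (cis ring fusion), and C3 by the chair, in which the acyloxy group must be equatorial because the axial site is flanked by the axial C1 methyl group and the axial lactone oxygen on C5. C5 needs the configuration that places the lactone oxygen syn to the C1 methyl group; this should result from the threo course (antiperiplanar open transition state) usual for Lewis acid silyloxyfuran aldols combined with Felkin–Anh attack anti to the vinyl group (C2 branch inside, methyl outside), which gives 14 and then 15 as drawn. The other matched pairing (erythro, C2 branch anti) gives the same C5 configuration with the opposite C6 carbinol, and because C6 is re-set in steps 12 and 13 both are usable; the two mismatched pairings are lost, and the weak methyl/vinyl discrimination at the quaternary centre is the least secure element. Regioselectivity (C5 to C6 first, C4 to C3 second) rests on the oxidation-level difference of the two termini, an acylal not being ionised by BF3 at −78 °C, and on C4 becoming nucleophilic only after C5 has reacted.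

Step 12
Reactants: 15 bicyclic lactone with axial C6 hydroxyl
Product: 16 C6 ketone (cis-fused α-methylene lactone, C3 O-isobutyrate, C2 isopropenyl, C1 methyl and vinyl)
Conditions: Dess–Martin periodinane, NaHCO3, CH2Cl2, 0 °C to rt
Reagents that add atoms: none
Why: Dess–Martin oxidation of the only free hydroxyl removes the provisional C6 stereocentre under neutral conditions that should not epimerise the α-acyloxy C5–H.

Step 13
Reactants: 16 C6 ketone
Product: 17 bicyclic lactone with equatorial C6 hydroxyl (cis to the lactone oxygen)
Conditions: NaBH4, CeCl3·7H2O, MeOH, −78 °C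
Reagents that add atoms: none
Why: Luche reduction: hydride adds along the axial trajectory on the face opposite the axial C1 methyl group and the axial C5–O bond (only axial hydrogens at C2 and C4 on that face), which should give the equatorial C6 alcohol, and the cerium salt suppresses conjugate reduction of the methylene lactone.

Step 14
Reactants: 17 bicyclic lactone with equatorial C6 hydroxyl
Product: 18 allylic alcohol (C2 side chain = 3-hydroxyprop-1-en-2-yl)
Conditions: SeO2 (0.3 equiv), t-BuOOH (3 equiv), salicylic acid (0.1 equiv), CH2Cl2, rt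
Reagents that add atoms: selenium dioxide O=[Se]=O (catalytic oxygen carrier); tert-butyl hydroperoxide CC(C)(C)OO
Why: Selenium dioxide ene reaction and [2,3]-shift on the only electron-rich 1,1-disubstituted alkene should oxidise its methyl group, since the vinyl group has no allylic hydrogen, the lactone methylene is electron-poor and the C2 methine is shielded by the neighbouring quaternary centre.

Step 15
Reactants: 18 allylic alcohol
Product: 19 epoxy alcohol (C2 side chain = 2-(hydroxymethyl)oxiran-2-yl)
Conditions: Ti(OiPr)4 (0.3 equiv), L-(+)-diisopropyl tartrate (0.36 equiv), t-BuOOH (2 equiv, anhydrous), 4 Å molecular sieves, CH2Cl2, −20 °C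
Reagents that add atoms: tert-butyl hydroperoxide CC(C)(C)OO
Why: Sharpless asymmetric epoxidation of a 2-substituted allylic alcohol: the L-(+)-tartrate ligand chooses the alkene face and sets the quaternary epoxide centre under reagent control, while the vinyl and lactone alkenes, which lack an allylic hydroxyl, should not react.

Step 16
Reactants: 19 epoxy alcohol
Product: 20 CNP0127398.1 (target)
Conditions: TEMPO (0.2 equiv), PhI(OAc)2 (1.2 equiv), CH2Cl2, rt
Reagents that add atoms: none
Why: Nitroxyl-catalysed oxidation, which should take the primary epoxy alcohol to the aldehyde and leave the hindered secondary C6 hydroxyl, the epoxide and the esters untouched.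

## Compound list

1 | 2-methyl-2-vinyloxirane (racemic) | CC1(CO1)C=C | starting material
2 | 3-methylbut-3-enoic acid | C=C(C)CC(=O)O | starting material
3 | (E)-4-hydroxy-3-methylbut-2-en-1-yl 3-methylbut-3-enoate | C=C(C)CC(=O)OC/C=C(\C)CO | intermediate
4 | (E)-4-[(tert-butyldiphenylsilyl)oxy]-3-methylbut-2-en-1-yl 3-methylbut-3-enoate | C=C(C)CC(=O)OC/C=C(\C)CO[Si](c1ccccc1)(c1ccccc1)C(C)(C)C | intermediate
5 | (2S,3S)-3-{[(tert-butyldiphenylsilyl)oxy]methyl}-3-methyl-2-(prop-1-en-2-yl)pent-4-enoic acid | C=C[C@](C)(CO[Si](c1ccccc1)(c1ccccc1)C(C)(C)C)[C@H](C(C)=C)C(=O)O | intermediate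
6 | (2S,3S)-3-{[(tert-butyldiphenylsilyl)oxy]methyl}-3-methyl-2-(prop-1-en-2-yl)pent-4-en-1-ol | C=C[C@](C)(CO[Si](c1ccccc1)(c1ccccc1)C(C)(C)C)[C@H](C(C)=C)CO | intermediate
7 | (2S,3S)-3-{[(tert-butyldiphenylsilyl)oxy]methyl}-3-methyl-2-(prop-1-en-2-yl)pent-4-enal | C=C[C@](C)(CO[Si](c1ccccc1)(c1ccccc1)C(C)(C)C)[C@H](C(C)=C)C=O | intermediate
8 | (2S,3S)-3-{[(tert-butyldiphenylsilyl)oxy]methyl}-3-methyl-2-(prop-1-en-2-yl)pent-4-ene-1,1-diyl bis(2-methylpropanoate) | C=C[C@](C)(CO[Si](c1ccccc1)(c1ccccc1)C(C)(C)C)[C@H](C(C)=C)C(OC(=O)C(C)C)OC(=O)C(C)C | intermediate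
9 | (2S,3S)-3-(hydroxymethyl)-3-methyl-2-(prop-1-en-2-yl)pent-4-ene-1,1-diyl bis(2-methylpropanoate) | C=C[C@](C)(CO)[C@H](C(C)=C)C(OC(=O)C(C)C)OC(=O)C(C)C | intermediate
10 | (2S,3S)-3-formyl-3-methyl-2-(prop-1-en-2-yl)pent-4-ene-1,1-diyl bis(2-methylpropanoate) | C=C[C@](C)(C=O)[C@H](C(C)=C)C(OC(=O)C(C)C)OC(=O)C(C)C | intermediate
11 | 3-bromofuran-2(5H)-one | O=C1OCC=C1Br | starting material
12 | 3-[(trimethylsilyl)methyl]furan-2(5H)-one | C[Si](C)(C)CC1=CCOC1=O | intermediate
13 | tert-butyldimethyl({3-[(trimethylsilyl)methyl]furan-2-yl}oxy)silane | C[Si](C)(C)Cc1ccoc1O[Si](C)(C)C(C)(C)C | intermediate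
14 | vinylogous aldol adduct: 3-[(trimethylsilyl)methyl]furan-2(5H)-one bearing at its 5-position the 1-hydroxy-2-methyl-2-vinyl-3-(prop-1-en-2-yl)-4,4-bis(isobutyryloxy)butyl chain, threo at the butenolide/carbinol pair | C=C[C@@](C)([C@H](C(C)=C)C(OC(=O)C(C)C)OC(=O)C(C)C)[C@H](O)[C@H]1OC(=O)C(C[Si](C)(C)C)=C1 | intermediate (not isolated)
15 | bicyclic lactone, axial C6 hydroxyl: cis-fused α-methylene-γ-butyrolactone on a cyclohexane with C1 methyl (syn to the lactone oxygen) and vinyl, C2 isopropenyl, C3 equatorial O-isobutyrate, C6 hydroxyl trans to the lactone oxygen | C=C[C@@]1(C)[C@H](C(C)=C)[C@@H](OC(=O)C(C)C)[C@@H]2C(=C)C(=O)O[C@@H]2[C@H]1O | intermediate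
16 | C6 ketone of 15 | C=C[C@@]1(C)[C@H](C(C)=C)[C@@H](OC(=O)C(C)C)[C@@H]2C(=C)C(=O)O[C@@H]2C1=O | intermediate
17 | bicyclic lactone, equatorial C6 hydroxyl (cis to the lactone oxygen), otherwise as 15 | C=C[C@@]1(C)[C@H](C(C)=C)[C@@H](OC(=O)C(C)C)[C@@H]2C(=C)C(=O)O[C@@H]2[C@@H]1O | intermediate
18 | allylic alcohol: as 17 with the C2 side chain 3-hydroxyprop-1-en-2-yl | C=C[C@@]1(C)[C@H](C(=C)CO)[C@@H](OC(=O)C(C)C)[C@@H]2C(=C)C(=O)O[C@@H]2[C@@H]1O | intermediate
19 | epoxy alcohol: as 17 with the C2 side chain 2-(hydroxymethyl)oxiran-2-yl | C=C[C@@]1(C)[C@H]([C@]2(CO)CO2)[C@@H](OC(=O)C(C)C)[C@@H]2C(=C)C(=O)O[C@@H]2[C@@H]1O | intermediate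
20 | CNP0127398.1: as 17 with the C2 side chain 2-formyloxiran-2-yl | C=C[C@@]1(C)[C@H]([C@]2(C=O)CO2)[C@@H](OC(=O)C(C)C)[C@@H]2C(=C)C(=O)O[C@@H]2[C@@H]1O | target

## Step count and risks

Total step count: 16. Longest linear sequence: 14 steps (steps 1 to 8 and 11 to 16); the furan reagent branch (steps 9 and 10) adds 2 steps.

**Step 11 (proposed new method).** The aldol stage may pair the aldehyde face and the simple diastereoselection the wrong way, so that C5 is formed with the configuration anti to the C1 methyl group and C4 and C3 follow it. The acyloxycarbenium ion may also lose a proton towards C2, or be intercepted by the C6 oxygen, before C4 closes the ring, and the allylsilane may be protodesilylated. The fallback separates the two bond formations and uses only known reaction types. It sets out from 10 and returns at 15. The BF3·OEt2-mediated vinylogous Mukaiyama aldol of 10 with 13 is stopped at −78 °C and 14 is isolated. Its C5/C6 diastereomers are separated, and those with the unwanted C5 configuration are equilibrated at the acidic butenolide γ-position (Et3N, CH2Cl2) and resubmitted. Silylation of the carbinol (TBSOTf, 2,6-lutidine, CH2Cl2) gives the silyl ether of 14, F1, in which the C6 oxygen can no longer take part. A separate Hosomi–Sakurai ring closure on the acylal (TMSOTf, CH2Cl2, −78 to −20 °C) then gives the silyl ether of 15, F2. HF·pyridine returns 15.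

**Step 3.** Incomplete control of the boron enolate geometry, weak facial discrimination by the controller, or a slow rearrangement at the trisubstituted allyl terminus would erode the diastereomeric and enantiomeric purity of the two stereocentres on which all later induction rests. The fallback sets out from 4 and returns at 5. A classical Ireland–Claisen rearrangement (LiN(iPr)2, Me3SiCl, THF, −78 °C to rt, then aqueous acid) through the same chair gives the racemic acid F3 with the same relative configuration. It is resolved by crystallisation of its salt with 1-phenylethylamine, F4 (the amine enantiomer is chosen so that the salt of 5 is the less soluble one). Acidification of the salt returns 5.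

**Step 14.** Late-stage allylic oxidation may attack the C2 methine, run on to the enal, or engage the lactone methylene, with loss of advanced material. The fallback sets out from 17 and returns at 18. An ene-type allylic chlorination of the isopropenyl group (N-chlorosuccinimide, PhSeCl catalyst, CH2Cl2, rt) gives the 3-chloroprop-1-en-2-yl compound F5. Silver-assisted hydrolysis (AgOTf, 2,6-lutidine, acetone/water) returns 18.

## Further compounds

F1 | step 11 | tert-butyldimethylsilyl ether of 14 (silylated at the carbinol oxygen) | C=C[C@@](C)([C@H](C(C)=C)C(OC(=O)C(C)C)OC(=O)C(C)C)[C@H](O[Si](C)(C)C(C)(C)C)[C@H]1OC(=O)C(C[Si](C)(C)C)=C1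
F2 | step 11 | tert-butyldimethylsilyl ether of 15 | C=C[C@@]1(C)[C@H](C(C)=C)[C@@H](OC(=O)C(C)C)[C@@H]2C(=C)C(=O)O[C@@H]2[C@H]1O[Si](C)(C)C(C)(C)C
F3 | step 3 | racemic acid (5 together with its enantiomer) | C=C[C@](C)(CO[Si](c1ccccc1)(c1ccccc1)C(C)(C)C)[C@H](C(C)=C)C(=O)O.C=C[C@@](C)(CO[Si](c1ccccc1)(c1ccccc1)C(C)(C)C)[C@@H](C(C)=C)C(=O)O
F4 | step 3 | 1-phenylethylammonium salt of 5 (configuration of the enantiopure amine not encoded in the SMILES) | C=C[C@](C)(CO[Si](c1ccccc1)(c1ccccc1)C(C)(C)C)[C@H](C(C)=C)C(=O)[O-].CC([NH3+])c1ccccc1
F5 | step 14 | allylic chloride: as 17 with the C2 side chain 3-chloroprop-1-en-2-yl | C=C[C@@]1(C)[C@H](C(=C)CCl)[C@@H](OC(=O)C(C)C)[C@@H]2C(=C)C(=O)O[C@@H]2[C@@H]1O
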